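All runs are simulated on assumed constants, and the scatter is random.

A ratio was what I left for the next person at the bench. Substrate went two ways, with second reagent to side product and with partner towards target, and I called the rate of the first way over the rate of the second the split (a selectivity factor).

| setting | Saturday's | Friday's | Wednesday's | Tuesday's | spring | autumn | noon | midnight |
|---|---|---|---|---|---|---|---|---|
| substrate | 0.20 M | 0.20 M | 0.20 M | 0.30 M | 0.20 M | 0.20 M (fed, over 50 min) | 0.20 M | 0.20 M (fed, over 50 min) |
| partner | 0.20 M | 0.20 M | 0.20 M | 0.20 M | 0.200 M (fed, over 12 min) | 0.200 M | 0.200 M | 0.200 M |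
| second reagent | 0.80 M | 1.1 M | 1.8 M | 0.80 M | 0.800 M | 0.800 M | 0.800 M | 0.800 M |
| temperature | 35 °C | 50 °C | 35 °C | 50 °C | 50 °C |  | 50 °C | 50 °C |
| remark | run made earlier | run made earlier | run made earlier | run made earlier | all else is in the flask from the start; the feed brings no volume worth counting | the addition at 30 °C, then warmed to 50 °C; the feed brings no volume worth counting | everything together at the start | all else is in the flask from the start; the feed brings no volume worth counting |
| time |  |  |  |  | 2.0 h | 2.0 h | 2.0 h | 2.0 h |

| run | time / h | side product / % | target / % |
|---|---|---|---|
| Saturday's | 0.500 | 12.7 | 0 |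
| Saturday's | 1.00 | 22.0 | 1.7 |
| Saturday's | 1.33 | 28.0 | 3.8 |
| Saturday's | 2.00 | 33.8 | 5.6 |
| Saturday's | 3.00 | 42.2 | 10.9 |
| Friday's | 0.200 | 23.2 | 4.1 |
| Friday's | 0.667 | 45.1 | 10.7 |
| Friday's | 1.00 | 49.1 | 16.1 |
| Friday's | 1.50 | 51.5 | 23.5 |
| Friday's | 2.50 | 55.7 | 29.4 |
| Wednesday's | 1.00 | 43.1 | 5.2 |
| Wednesday's | 2.00 | 58.8 | 12.4 |
| Wednesday's | 3.00 | 62.8 | 15.7 |
| Wednesday's | 4.00 | 65.2 | 18.9 |
| Wednesday's | 5.00 | 64.8 | 21.2 |
| Tuesday's | 0.200 | 16.6 | 3.1 |
| Tuesday's | 0.333 | 22.5 | 2.9 |
| Tuesday's | 0.667 | 35.4 | 8.8 |
| Tuesday's | 1.33 | 44.0 | 19.0 |
| Tuesday's | 2.50 | 46.0 | 26.8 |

(standard deviation of a reading: 1 percentage point)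

1. the flask that comes out highest in amount of side product, in percent of the substrate charged; "all alike" if 1.5 percentage points covers them all (spring / autumn / noon / midnight / all alike)
2. amount of side product at the end, in percent of the substrate charged, spring
3. amount of side product at the end, in percent of the substrate charged, autumn
4. amount of side product at the end, in percent of the substrate charged, noon
5. amount of side product at the end, in percent of the substrate charged, midnight

- a reading or a percentage of target counts all its forms, free or not

Friday's first reading of side product over Tuesday's was 1.40, while their second reagent stood at 1.38 to one, though Tuesday's held more substrate. So I took the side step as first order in substrate and in second reagent. Taking the partner step as first order in substrate too, substrate cancels, and the split is a constant times second reagent over partner.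

Friday's run had slowed near 55.7% of side product. With equal charges I took the rest as partner used, and summing the split over that partner put the constant at 0.173; Wednesday's colder run gave 0.166. That made 0.692 the split of side rate over partner rate at the start of noon.

My note said two things. Expect no gain from feeding substrate: the split holds no substrate, so I expected midnight and autumn near noon, a little short if substrate was left at the end. Leave spring's partner feed alone: over its 12 min partner averaged about half its charge, so the split in spring was near 1.38, above noon's, and I expected spring on top.

The forecast named spring, with 52% for spring, 47% for autumn, 47.5% for noon and 46.5% for midnight, holding that “Feeding partner leaves substrate exposed early”.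

Spring came out highest at 50.2%, above noon's 45.8%, midnight's 43.9% and autumn's 42.9%.

    substrate + partner → intermediate (k = 5.30 /M/h, Ea = 65.0 kJ/mol)
    substrate + second reagent → side product (k = 1.30 /M/h, Ea = 66.0 kJ/mol)
    substrate + target ⇌ idle adduct, settled at all times (K = 140 /M, ΔH = 13.0 kJ/mol)
    second reagent + intermediate → target (k = 1.10 /M/h, Ea = 81.0 kJ/mol)
    (constants at 50 °C)

Up to the end of its feed, spring made 2.14 of side product per partner used, more than the 0.692 I had read from the runs for noon's starting split, and 59% of its side step's turnover stood behind it at 0.400 h, against 11% for the step to target. With partner at full charge and 0.20 M of second reagent the constants above give a split of 0.245 at 50 °C, and that flask, otherwise spring's recipe, ended with 19.9% of side product and 45.0% as intermediate.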